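A pitfall first: X at the end of a run is no yield of the catalysis, but what is still left of a middle product, since X goes on to G while Z is still feeding it.

    X → G (k1 = 0.36 /s)
    Z + L ⇌ Z.L (K2 = 15 /M, k2 = 1600 /M/s)
    Z.L → L + X (k3 = 450 /s)

| setting | violet | ochre | green | blue |
|---|---|---|---|---|
| Z | 0.012 M | 0.025 M | 0.050 M | 0.10 M |
| L | 0.5 mol% | 0.5 mol% | 0.5 mol% | 0.5 mol% |
| time | 20 s | 20 s | 20 s | 20 s |

- amount of X at the end, in percent of the Z charged for violet, ochre, green, blue, in this order
- how the row runs (falls, then rises / rises all the way / rises, then falls / hardly changes / falls all the way)

- "hardly changes" means that all values lie within two and a half points (for a concentration: within two and a half percent of the largest)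
- run time (violet): 20 s

We follow one molecule of Z through violet and ask for its chances at each fork.

1. First instants, violet. L is charged at 0.5 mol% of Z, so c(L) = 6.00 × 10⁻⁵ M, and a molecule of Z binds with a half-life of 7.2 s, forward step counted, L held at its charge. K2 times c(Z) at the start is 0.18, less than one, so free L is the resting state of the catalyst.

2. The fork, violet. Z.L can go back to Z + L at 107 /s or on to X at 450 /s, so its chance of going on is 0.808. Z.L lasts 0.00180 s, far shorter than the binding half-life, so we may treat each visit as instantaneous. This gives the passage constant kZ, the chance of going on times k2 times c(L) with L held at its charge, a pseudo-first-order rate constant for the loss of Z: 0.0776 /s in violet.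

3. Middle, violet. X is lost at kX = 0.36 /s, faster than Z passes, so X trails Z. Its share of the charge is kZ/(kX − kZ) · (exp(−kZ·t) − exp(−kX·t)).

4. End, violet. The half-life of X, 1.9 s, is shorter than the run, so the second exponential has faded. We reckon 21.2% of Z left, with X at 0.275 of that, which the full expression puts at 5.80%.

5. The row. L follows the charge, so kZ grows with it: 0.162 /s in ochre, 0.323 /s in green, 0.647 /s in blue. In blue kZ exceeds kX, so we reckon <0.001% of Z left at 20 s, with X by then decaying at its own constant. The expression gives 3.15% for ochre, 0.712% for green and 0.168% for blue, so we expect a row that falls all the way.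

The forecast gives 5.9%, 3.4%, 0.79% and 0.19%, each above ours, and a row that falls all the way, on the grounds that “higher charges convert faster”.

The flasks give 5.88%, 3.33%, 0.795% and 0.188%, a row that falls all the way. Violet held 21.8% of its Z at 20 s, and the trailing ratio from kZ, applied to that amount, gives 5.98% X. In ochre the passage constant 0.162 /s gives 3.92% of Z left at 20 s, and ochre held 4.22%.

The constants were set for the occasion; the rest is arithmetic.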